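## Retrosynthetic overview
1. 26 ⇐ 25: the last bond is O3–C10, made by transannular SN1 etherification. Ring order: A/B′ decalin, then the 7/5 core by a 1,2-shift, then C and D together, then the oxa-bridge.
2. 25 ⇐ 22: one cationic bicyclisation forms C8–C14, C13–C17 and C20–CH3, and excess AlMe3 then installs C10–CH3.
3. 22 ⇐ 21: a semipinacol 1,2-shift moves C5 from C10 to C9. Ring B′ contracts 6→5, ring A expands 6→7, and quaternary C9 is created.
4. 21 ⇐ 16 + 9 by B-alkyl Suzuki union (C9–C11). 14 ⇐ 11 + 13 by formal [4+2] annulation (C4–C5 and C1–C10).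
5. 9 ⇐ 2 + 6 + CH2(Bpin)2. The E-tetrasubstituted alkene from 2,3-dimethylbutadiene/Br2 encodes the trans C13/C14 methyl pair.

Assumption: 4-methylpent-1-en-3-one and cyclohexane-1,2-dione are taken as catalogue chemicals. Atom labels follow the triterpenoid numbering of the target (C3 = OCH, C4 = CMe2, C5/C9 = 5/7 fusion carbons, C10 = O–C–CH3, C13/C14 = C/D fusion carbons, C20 = side-chain carbon), and α is the face of H-5.

## Route

Step 1
Reactants: 1 2,3-dimethylbuta-1,3-diene
Product: 2 (E)-1,4-dibromo-2,3-dimethylbut-2-ene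
Conditions: Br2, CH2Cl2, −20 °C; crystallise
Reagents that add atoms: bromine, BrBr
Why: Electrophilic 1,4-addition of bromine to a 1,3-diene under thermodynamic control gives the crystalline E-dibromide, which fixes the alkene geometry used in step 15.

Step 2
Reactants: 3 3-chloro-2-methylprop-1-ene; 4 1-bromo-3-methylbut-2-ene
Product: 6 2,6-dimethylhepta-1,5-diene, via methallylmagnesium chloride 5 (not isolated)
Conditions: Mg, THF, 0 °C; then 4, 0 °C
Reagents that add atoms: none
Why: In this allyl–allyl Grignard coupling the methallyl nucleophile is symmetric and attacks the primary carbon of prenyl bromide by SN2.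

Step 3
Reactants: 6 2,6-dimethylhepta-1,5-diene; 2 (E)-1,4-dibromo-2,3-dimethylbut-2-ene
Product: 8 (2E)-1-bromo-2,3,10-trimethyl-6-methylideneundeca-2,9-diene, via allyllithium 7 (not isolated)
Conditions: n-BuLi, TMEDA, hexane, 23 °C; inverse addition to 2 (3 equiv), THF, −78 °C
Reagents that add atoms: none
Why: Allylic lithiation of the isopropenyl methyl gives a symmetric 2-substituted allyllithium, and SN2 on excess dibromide gives the mono-substituted product with the E geometry retained.

Step 4
Reactants: 8 (2E)-1-bromo-2,3,10-trimethyl-6-methylideneundeca-2,9-diene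
Product: 9 2-[(3E)-3,4,11-trimethyl-7-methylidenedodeca-3,10-dien-1-yl]-4,4,5,5-tetramethyl-1,3,2-dioxaborolane
Conditions: CH2(Bpin)2, NaOt-Bu, THF, 23 °C
Reagents that add atoms: bis(pinacolatoboryl)methane, CC1(C)OB(CB2OC(C)(C)C(C)(C)O2)OC1(C)C
Why: Deborylative alkylation of a geminal bis(boronate) lets the α-boryl carbanion displace the allylic bromide by SN2 and brings in C11.

Step 5
Reactants: 10 cyclohexane-1,2-dione
Product: 11 2-(triethylsilyloxy)cyclohex-2-en-1-one
Conditions: TESCl, Et3N, DMAP (cat.), CH2Cl2, 0 °C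
Reagents that add atoms: chlorotriethylsilane, CC[Si](Cl)(CC)CC
Why: O-silylation of the diosphenol tautomer gives an enone that already carries the future C10 oxygen.

Step 6
Reactants: 12 4-methylpent-1-en-3-one
Product: 13 tert-butyl(dimethyl)[(4-methylpenta-1,3-dien-3-yl)oxy]silane
Conditions: TBSOTf, Et3N, Et2O, 0 °C
Reagents that add atoms: tert-butyldimethylsilyl triflate, CC(C)(C)[Si](C)(C)OS(=O)(=O)C(F)(F)F
Why: Soft enolisation and silylation can only engage the isopropyl C–H, so a single 2-silyloxydiene forms.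

Step 7
Reactants: 11 2-(triethylsilyloxy)cyclohex-2-en-1-one; 13 tert-butyl(dimethyl)[(4-methylpenta-1,3-dien-3-yl)oxy]silane
Product: 14 (4aS,8aS)-6-(tert-butyldimethylsilyloxy)-5,5-dimethyl-8a-(triethylsilyloxy)-3,4,4a,5,8,8a-hexahydronaphthalen-1(2H)-one
Conditions: chiral o-tolyl-oxazaborolidinium triflimide (20 mol %, the antipode giving 4aS,8aS), CH2Cl2, −78 → −40 °C
Reagents that add atoms: none
Why: In this Lewis-acid-catalysed formal [4+2] annulation (Mukaiyama–Michael then intramolecular Michael) the nucleophilic CMe2 terminus bonds to the enone β-carbon, the cyclic acceptor forces H-5 and O-10 cis, and the catalyst sets their absolute sense.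

Step 8
Reactants: 14 the bicyclic ketone
Product: 16 C8=C9 enol triflate of 14, via potassium enolate 15 (not isolated)
Conditions: KHMDS, THF, −78 °C; PhNTf2, −78 → 0 °C
Reagents that add atoms: N-phenylbis(trifluoromethanesulfonimide), O=S(=O)(N(c1ccccc1)S(=O)(=O)C(F)(F)F)C(F)(F)F
Why: In this enolate O-triflation C10 is fully substituted and C3 is masked as its enol ether, so only C8 can be deprotonated.

Step 9
Reactants: 16 the enol triflate; 9 the homoallylic boronate
Product: 17 coupled tetraene (decalin with a C8=C9 alkene bearing the C11–C27 chain; 10α-OTES; C2=C3 TBS enol ether)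
Conditions: Pd(OAc)2, RuPhos, K3PO4, toluene/H2O, 60 °C
Reagents that add atoms: none
Why: The B-alkyl Suzuki–Miyaura coupling of a vinyl triflate forms C9–C11 without touching either alkene geometry or the stereocentres.

Step 10
Reactants: 17 the coupled tetraene
Product: 18 10α-hydroxy-3-ketone
Conditions: TBAF, AcOH, THF, 0 → 23 °C
Reagents that add atoms: none
Why: Buffered fluoride desilylation frees the tertiary allylic alcohol and converts the silyl enol ether into the C3 ketone in one operation.

Step 11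
Reactants: 18 the 10α-hydroxy-3-ketone
Product: 19 (3S)-3β,10α-diol
Conditions: (R)-Me-CBS (20 mol %), catecholborane, toluene, −78 °C
Reagents that add atoms: none
Why: The CBS reduction differentiates the CMe2 side from the CH2 side of the ketone, so the catalyst sets the 3S (3β) carbinol, and catecholborane does not hydroborate the alkenes at −78 °C.

Step 12
Reactants: 19 the 3β,10α-diol
Product: 20 3β-OTBS 10α-allylic alcohol
Conditions: TBSOTf (1.1 equiv), 2,6-lutidine, CH2Cl2, −78 °C
Reagents that add atoms: tert-butyldimethylsilyl triflate, CC(C)(C)[Si](C)(C)OS(=O)(=O)C(F)(F)F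
Why: Selective silylation protects the secondary alcohol over the tertiary one, and the bulky 3β-OTBS also disfavours the decalin conformer that would place it axial.

Step 13
Reactants: 20 the 3β-OTBS 10α-allylic alcohol
Product: 21 8α,9α-epoxy-10α-ol
Conditions: VO(acac)2 (5 mol %), t-BuOOH, toluene, 0 °C
Reagents that add atoms: tert-butyl hydroperoxide, CC(C)(C)OO
Why: Hydroxyl-directed vanadium epoxidation oxidises only the allylic-alcohol alkene, syn to the 10α-OH, and this sets C8 and C9.

Step 14
Reactants: 21 the 8α,9α-epoxy-10α-ol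
Product: 22 8α-hydroxy-5(10→9)abeo-10-ketone (trans-fused 7/5 core; C9 quaternary)
Conditions: ZnBr2 (30 mol %), CH2Cl2, 0 °C
Reagents that add atoms: none
Why: In this semipinacol rearrangement of a 2,3-epoxy alcohol the tertiary C9–O bond opens and C5 migrates to the β face anti to it. C5 is the more substituted migrating carbon and leads to a fused rather than a bridged ketone. The shift contracts ring B′, expands ring A, inverts C9 and retains C5 and C8.

Step 15
Reactants: 22 the 8α-hydroxy ketone
Product: 25 tetracyclic 10-methyl-10-carbinol (3β-OTBS; C10 epimers inconsequential), via secondary triflate 23 (not isolated), via tetracyclic ketone 24 (not isolated)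
Conditions: Tf2O, 2,6-di-tert-butyl-4-methylpyridine, CH2Cl2, −90 °C; then AlMe3 (8 equiv), −90 → 23 °C; Rochelle salt
Reagents that add atoms: trimethylaluminium, C[Al](C)C
Why: Proposed new method: the C8 triflate, tamed by the β-carbonyl, ionises on warming with backside participation of the tethered E-tetrasubstituted alkene (inversion at C8; cis B/C fusion forced by the C11 tether; chair–chair anti addition giving 8α-H, 14β-Me and 13α-Me); the 1,1-disubstituted alkene then closes ring D; the C20 cation takes CH3 from the methylaluminate on its open β face because the axial 13α-methyl blocks the α face; excess AlMe3 finally adds to the C10 ketone; the closest known reaction types are sulfonate- or allyl-cation-initiated polyene cyclisation and the methylation of tertiary carbocations and ketones by AlMe3.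

Step 16
Reactants: 25 the 10-methyl-10-carbinol
Product: 26 the target (CNP0284367.1)
Conditions: p-TsOH·H2O (10 mol %), CH2Cl2, 0 → 23 °C
Reagents that add atoms: none
Why: In this SN1 desilylative etherification the tertiary C10 cation is captured transannularly by the 3β-oxygen, so the bridge geometry dictates the C10 configuration, and the short mild exposure spares the trisubstituted alkene.

## Compound list
1 | 2,3-dimethylbuta-1,3-diene | C=C(C)C(C)=C | starting material
2 | (E)-1,4-dibromo-2,3-dimethylbut-2-ene | BrC/C(C)=C(C)/CBr | intermediate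
3 | 3-chloro-2-methylprop-1-ene | C=C(C)CCl | starting material
4 | 1-bromo-3-methylbut-2-ene | CC(C)=CCBr | starting material
5 | methallylmagnesium chloride | C=C(C)C[Mg]Cl | intermediate
6 | 2,6-dimethylhepta-1,5-diene | C=C(C)CCC=C(C)C | intermediate
7 | [2-(4-methylpent-3-enyl)allyl]lithium | [Li]CC(=C)CCC=C(C)C | intermediate
8 | (2E)-1-bromo-2,3,10-trimethyl-6-methylideneundeca-2,9-diene | BrC/C(C)=C(C)/CCC(=C)CCC=C(C)C | intermediate
9 | homoallylic pinacol boronate (C11–C27 unit) | CC1(C)OB(CC/C(C)=C(C)/CCC(=C)CCC=C(C)C)OC1(C)C | intermediate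
10 | cyclohexane-1,2-dione | O=C1CCCCC1=O | starting material
11 | 2-(triethylsilyloxy)cyclohex-2-en-1-one | O=C1CCCC=C1O[Si](CC)(CC)CC | intermediate
12 | 4-methylpent-1-en-3-one | C=CC(=O)C(C)C | starting material
13 | tert-butyl(dimethyl)[(4-methylpenta-1,3-dien-3-yl)oxy]silane | C=CC(O[Si](C)(C)C(C)(C)C)=C(C)C | intermediate
14 | (4aS,8aS) cis-decalone (C9 ketone, 10α-OTES, C2=C3 TBS enol ether) | O=C1CCC[C@H]2C(C)(C)C(O[Si](C)(C)C(C)(C)C)=CC[C@@]12O[Si](CC)(CC)CC | intermediate
15 | potassium C8=C9 enolate of 14 | [K+].[O-]C1=CCC[C@H]2C(C)(C)C(O[Si](C)(C)C(C)(C)C)=CC[C@@]12O[Si](CC)(CC)CC | intermediate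
16 | C8=C9 enol triflate | O=S(=O)(OC1=CCC[C@H]2C(C)(C)C(O[Si](C)(C)C(C)(C)C)=CC[C@@]12O[Si](CC)(CC)CC)C(F)(F)F | intermediate
17 | coupled tetraene | CC(C)=CCCC(=C)CC/C(C)=C(C)/CCC1=CCC[C@H]2C(C)(C)C(O[Si](C)(C)C(C)(C)C)=CC[C@@]12O[Si](CC)(CC)CC | intermediate
18 | 10α-hydroxy-3-ketone | CC(C)=CCCC(=C)CC/C(C)=C(C)/CCC1=CCC[C@H]2C(C)(C)C(=O)CC[C@@]12O | intermediate
19 | (3S)-3β,10α-diol | CC(C)=CCCC(=C)CC/C(C)=C(C)/CCC1=CCC[C@H]2C(C)(C)[C@@H](O)CC[C@@]12O | intermediate
20 | 3β-OTBS 10α-allylic alcohol | CC(C)=CCCC(=C)CC/C(C)=C(C)/CCC1=CCC[C@H]2C(C)(C)[C@@H](O[Si](C)(C)C(C)(C)C)CC[C@@]12O | intermediate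
21 | 8α,9α-epoxy-10α-ol | CC(C)=CCCC(=C)CC/C(C)=C(C)/CC[C@@]13O[C@@H]1CC[C@H]2C(C)(C)[C@@H](O[Si](C)(C)C(C)(C)C)CC[C@]23O | intermediate
22 | 8α-hydroxy-5(10→9)abeo-10-ketone | CC(C)=CCCC(=C)CC/C(C)=C(C)/CC[C@@]12[C@H](O)CC[C@H]1C(C)(C)[C@@H](O[Si](C)(C)C(C)(C)C)CCC2=O | intermediate
23 | C8 α-triflate of 22 | CC(C)=CCCC(=C)CC/C(C)=C(C)/CC[C@@]12[C@H](OS(=O)(=O)C(F)(F)F)CC[C@H]1C(C)(C)[C@@H](O[Si](C)(C)C(C)(C)C)CCC2=O | intermediate
24 | tetracyclic 10-ketone (3β-OTBS) | CC(C)=CCC[C@]1(C)CC[C@]2(C)[C@H]3CC[C@H]4C(C)(C)[C@@H](O[Si](C)(C)C(C)(C)C)CCC(=O)[C@@]43CC[C@@]2(C)C1 | intermediate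
25 | tetracyclic 10-methyl-10-carbinol (C10 undefined) | CC(C)=CCC[C@]1(C)CC[C@]2(C)[C@H]3CC[C@H]4C(C)(C)[C@@H](O[Si](C)(C)C(C)(C)C)CCC(C)(O)[C@@]43CC[C@@]2(C)C1 | intermediate
26 | CNP0284367.1 | CC(C)=CCC[C@]1(C)CC[C@]2(C)[C@H]3CC[C@H]4C(C)(C)[C@@H]5CC[C@@](C)(O5)[C@@]43CC[C@@]2(C)C1 | target

## Step count and risks
Total steps: 16. Longest linear sequence: 11 (steps 5, 7, 8, 9, 10, 11, 12, 13, 14, 15, 16). The branch through steps 1, 3, 4 and then 9–16 is equally long.

**Step 7.** The α-silyloxy enone may be too poor an acceptor for the hindered diene. The fallback sets out from 13 and returns at 14. Commercial cyclohex-2-enone is annulated with 13 under the same oxazaborolidinium catalysis, a well-precedented pairing, to give the C10–H cis-decalone F1. Its thermodynamic ring-fusion enolate is oxygenated on the convex face (KOt-Bu, O2, P(OEt)3) to give the 10α-hydroxy ketone F2. Silylation with TESOTf/2,6-lutidine then gives 14.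

**Step 14.** C1 could migrate instead of C5, which would give a bridged ketone.

**Step 15 (the proposed new step).** It could fail by elimination to the cyclopentene, by premature methyl capture at C13, or through the wrong chair. The fallback sets out from 22 and returns at 24, and it splits the event into known operations. MsCl/Et3N gives the C8 mesylate F3. Me2AlCl in CH2Cl2 (−78 → 0 °C) drives the sulfonate π-cyclisation, which ends by chloride capture and gives the tetracyclic keto C20 chloride F4. AlMe3 at −78 °C then methylates the tertiary chloride to give 24, and MeLi/CeCl3 gives 25.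

Further compounds
F1 | step 7 | (4aR,8aR-type) cis-decalone with H at C10 (C2=C3 TBS enol ether) | O=C1CCC[C@H]2C(C)(C)C(O[Si](C)(C)C(C)(C)C)=CC[C@@H]12
F2 | step 7 | 10α-hydroxy cis-decalone | O=C1CCC[C@H]2C(C)(C)C(O[Si](C)(C)C(C)(C)C)=CC[C@@]12O
F3 | step 15 | C8 α-mesylate of 22 | CC(C)=CCCC(=C)CC/C(C)=C(C)/CC[C@@]12[C@H](OS(C)(=O)=O)CC[C@H]1C(C)(C)[C@@H](O[Si](C)(C)C(C)(C)C)CCC2=O
F4 | step 15 | tetracyclic 10-keto C20 chloride (C20 undefined) | CC(C)=CCCC1(Cl)CC[C@]2(C)[C@H]3CC[C@H]4C(C)(C)[C@@H](O[Si](C)(C)C(C)(C)C)CCC(=O)[C@@]43CC[C@@]2(C)C1
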